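**Retrosynthetic overview**

1. Target 28 comes from the fully protected trienoyl pyridone 26 by O4-demethylation (LiI) and global fluoride desilylation.
2. The strategy rests on the ketone carbon C1', which lies between pyridone C3 (ring A, flanked by C2=O and C4–O) and triene carbon C2'. Both neighbours are innately nucleophilic, so C3 is reversed in polarity as iodide 9 and joined to trienylstannane 24 through carbon monoxide 25 as a one-carbon electrophile.
3. Iodide 9 comes from 5-bromo-2,4-dimethoxypyridine 1 and silyloxycyclohexanone 2 by aryllithium addition (sets the cis-1,4-dioxygenated ring B), then N-oxide, N-hydroxypyridone, SEM ether and C3 iodination.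
4. Stannane 24 comes from butanal 10 by organocatalytic α-hydroxymethylation (sets C8'), Wittig and Horner–Wadsworth–Emmons olefinations and alkyne hydrostannation.
5. No ring is formed: pyridine ring A and cyclohexane ring B are purchased and joined in step 1.

Key step: step 14

Remark: TBS = tert-butyldimethylsilyl, SEM = [2-(trimethylsilyl)ethoxy]methyl, primed locants refer to the decatrienoyl chain (C1' = ketone carbon). The facial sense of step 6 is assigned by the usual shielding model of diarylprolinol silyl ether enamines, and 1, 2, 10, 11, 12, 18, 19 and 25 are taken as purchasable.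

**Route**

Step 1
Reactants: 1 5-bromo-2,4-dimethoxypyridine; 2 4-[(tert-butyldimethylsilyl)oxy]cyclohexan-1-one
Product: 4 cis-4-[(tert-butyldimethylsilyl)oxy]-1-(4,6-dimethoxypyridin-3-yl)cyclohexan-1-ol (tertiary OH and OTBS on the same ring face), via (4,6-dimethoxypyridin-3-yl)lithium 3 (not isolated)
Conditions: n-BuLi, THF, −78 °C; then 2, −78 → −40 °C; H2O quench
Reagents that add atoms: none
Why: Bromine–lithium exchange at C5 is fast at −78 °C and the ortho-methoxy aryllithium should add to the ketone (1,2-addition of an organolithium) mainly along the equatorial trajectory of the chair that carries OTBS equatorial, which places the new tertiary OH axial and cis to the silyloxy group, the minor trans isomer being removed by chromatography.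

Step 2
Reactants: 4 the dimethoxypyridyl carbinol
Product: 5 5-{cis-4-[(TBS)oxy]-1-hydroxycyclohexyl}-2,4-dimethoxypyridine 1-oxide
Conditions: mCPBA, CH2Cl2, 0 °C → rt
Reagents that add atoms: 3-chloroperoxybenzoic acid (mCPBA), OOC(=O)c1cccc(Cl)c1
Why: The ring nitrogen, made more nucleophilic by the 4-methoxy group, is the only site that should accept electrophilic oxygen from the peracid (pyridine N-oxidation), while the silyl ether and the tertiary alcohol are inert.

Step 3
Reactants: 5 the pyridine N-oxide
Product: 7 5-{cis-4-[(TBS)oxy]-1-hydroxycyclohexyl}-1-hydroxy-4-methoxypyridin-2(1H)-one, via 1-acetoxypyridin-2-one 6 (not isolated)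
Conditions: AcCl, 2,6-di-tert-butyl-4-methylpyridine (cat.), CH2Cl2, 0 → 40 °C; evaporate; then MeOH, NaHCO3, rt
Reagents that add atoms: none
Why: O-Acetylation of the N-oxide gives an N-acetoxy-2-methoxypyridinium chloride whose chloride removes the O2 methyl group by SN2 attack (the classical acyl chloride rearrangement of 2-alkoxypyridine N-oxides to 1-acyloxy-2-pyridones, O2 reacting in preference to O4 because it sits on the carbon next to the cationic nitrogen), and the activated N–O acetate is then cleaved by buffered methanolysis.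

Step 4
Reactants: 7 the N-hydroxypyridone
Product: 8 5-{cis-4-[(TBS)oxy]-1-hydroxycyclohexyl}-4-methoxy-1-{[2-(trimethylsilyl)ethoxy]methoxy}pyridin-2(1H)-one
Conditions: SEMCl, iPr2NEt, CH2Cl2, 0 °C → rt
Reagents that add atoms: 2-(trimethylsilyl)ethoxymethyl chloride (SEMCl), C[Si](C)(C)CCOCCl
Why: The acidic N-hydroxy group of the cyclic hydroxamic acid is alkylated on oxygen by the reactive chloromethyl ether under mild amine base (O-alkylation), whereas the hindered tertiary alcohol should not react.

Step 5
Reactants: 8 the N-SEM-oxy pyridone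
Product: 9 5-{cis-4-[(TBS)oxy]-1-hydroxycyclohexyl}-3-iodo-4-methoxy-1-{[2-(trimethylsilyl)ethoxy]methoxy}pyridin-2(1H)-one
Conditions: NIS, MeCN, rt, dark
Reagents that add atoms: N-iodosuccinimide (NIS), O=C1CCC(=O)N1I
Why: C3 is the nucleophilic α-carbon of the vinylogous carbamate between the C2 carbonyl and the C4 methoxy group and the only such position left open now that C5 is substituted, so electrophilic iodination should occur there.

Step 6
Reactants: 10 butanal; 11 formaldehyde (37% aqueous); 12 ethyl (triphenylphosphoranylidene)acetate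
Product: 14 ethyl (2E,4R)-4-(hydroxymethyl)hex-2-enoate, via (S)-2-(hydroxymethyl)butanal 13 (not isolated)
Conditions: (R)-2-[diphenyl(trimethylsilyloxy)methyl]pyrrolidine (10 mol %), pH 7 phosphate buffer, toluene, rt; then 12 (excess), rt
Reagents that add atoms: none
Why: The (E)-enamine of butanal with the (R)-diarylprolinol silyl ether is attacked by formaldehyde on the face away from the diphenyl(silyloxy)methyl group (organocatalytic enantioselective α-hydroxymethylation), which sets the (S)-aldehyde centre, and the configurationally labile β-hydroxy aldehyde is trapped at once by E-selective Wittig olefination with the stabilized ylide, the centre becoming C4 (R) of the enoate.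

Step 7
Reactants: 14 the hydroxy enoate
Product: 15 ethyl (2E,4R)-4-{[(tert-butyldimethylsilyl)oxy]methyl}hex-2-enoate
Conditions: TBSCl, imidazole, CH2Cl2, rt
Reagents that add atoms: tert-butyldimethylsilyl chloride (TBSCl), CC(C)(C)[Si](C)(C)Cl
Why: Imidazole-promoted silylation of the unhindered primary alcohol is routine and does not touch the enoate or the stereocentre.

Step 8
Reactants: 15 the silyloxy enoate
Product: 16 (2E,4R)-4-{[(tert-butyldimethylsilyl)oxy]methyl}hex-2-en-1-ol
Conditions: iBu2AlH, CH2Cl2, −78 °C; aq. potassium sodium tartrate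
Reagents that add atoms: none
Why: Two hydride equivalents from iBu2AlH reduce the conjugated ester in 1,2-fashion to the allylic alcohol at low temperature without conjugate reduction or loss of the silyl ether.

Step 9
Reactants: 16 the allylic alcohol
Product: 17 (2E,4R)-4-{[(tert-butyldimethylsilyl)oxy]methyl}hex-2-enal
Conditions: MnO2, CH2Cl2, rt
Reagents that add atoms: none
Why: MnO2 oxidizes allylic alcohols selectively under neutral heterogeneous conditions, so the E geometry and the γ-stereocentre of the enal should be preserved.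

Step 10
Reactants: 18 3-bromo-1-(trimethylsilyl)prop-1-yne; 19 triethyl phosphite
Product: 20 diethyl [3-(trimethylsilyl)prop-2-yn-1-yl]phosphonate
Conditions: neat, 120 °C, EtBr distilled off
Reagents that add atoms: none
Why: The Michaelis–Arbuzov reaction of the reactive propargylic bromide with the phosphite gives the phosphonate, the silyl group blocking isomerization to an allene.

Step 11
Reactants: 17 the enal; 20 the propargyl phosphonate
Product: 22 tert-butyl{[(2R,3E,5E)-2-ethyl-8-(trimethylsilyl)octa-3,5-dien-7-yn-1-yl]oxy}dimethylsilane, via lithiated phosphonate 21 (not isolated)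
Conditions: LiN(SiMe3)2, THF, −78 °C; then 17, −78 → 0 °C
Reagents that add atoms: none
Why: The preformed stabilized phosphonate anion adds to the aldehyde faster than it deprotonates the γ-position, and the Horner–Wadsworth–Emmons elimination should give the new C5=C6 double bond with E geometry.

Step 12
Reactants: 22 the silylated dienyne
Product: 23 tert-butyl{[(2R,3E,5E)-2-ethylocta-3,5-dien-7-yn-1-yl]oxy}dimethylsilane
Conditions: K2CO3 (cat.), MeOH, rt
Reagents that add atoms: none
Why: Methoxide cleaves the alkynyl C–Si bond (protodesilylation of a trimethylsilylalkyne) far faster than it attacks the primary TBS ether.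

Step 13
Reactants: 23 the terminal dienyne
Product: 24 tributyl[(1E,3E,5E,7R)-7-{[(tert-butyldimethylsilyl)oxy]methyl}nona-1,3,5-trien-1-yl]stannane
Conditions: Bu3SnH, PdCl2(PPh3)2 (cat.), THF, 0 °C; Et3N-deactivated silica
Reagents that add atoms: tributyltin hydride, CCCC[SnH](CCCC)CCCC
Why: Palladium-catalysed hydrostannation adds Sn–H syn across the terminal alkyne of the conjugated enyne with tin at the unhindered terminal carbon, which should give the (1E)-stannane and leave the existing diene unchanged.

Step 14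
Reactants: 9 the 3-iodopyridone; 24 the trienylstannane; 25 carbon monoxide
Product: 26 3-[(2E,4E,6E,8R)-8-{[(TBS)oxy]methyl}deca-2,4,6-trienoyl]-5-{cis-4-[(TBS)oxy]-1-hydroxycyclohexyl}-4-methoxy-1-{[2-(trimethylsilyl)ethoxy]methoxy}pyridin-2(1H)-one
Conditions: Pd2(dba)3 (5 mol %), AsPh3 (40 mol %), CO (3 atm), NMP, 55 °C, dark
Reagents that add atoms: none
Why: Zerovalent palladium (from Pd2(dba)3 and AsPh3) adds oxidatively to the C3–I bond of 9, CO inserts into the resulting divalent arylpalladium iodide to give an aroylpalladium species, the trienyl group is transferred from tin with retention of alkene geometry, and reductive elimination releases trienone 26 and Bu3SnI. The closest known reaction type is the carbonylative Stille coupling of hindered aryl and heteroaryl iodides with alkenylstannanes to give aryl alkenyl ketones. No ring is closed and no stereocentre is created; the two skeletal bonds C3–C1' and C1'–C2' are formed. The selectivity needed is carbonylative over direct coupling, and it is secured by the CO pressure together with the flanking C2 carbonyl and C4 methoxy groups, which slow transmetalation at the crowded arylpalladium stage so that CO insertion comes first. The all-E geometry is carried over from stannane 24, and because the medium is neutral the C8' stereocentre, which becomes vinylogously acidic only once the ketone exists, is not exposed to base.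

Step 15
Reactants: 26 the protected trienoyl pyridone
Product: 27 3-[(2E,4E,6E,8R)-8-{[(TBS)oxy]methyl}deca-2,4,6-trienoyl]-5-{cis-4-[(TBS)oxy]-1-hydroxycyclohexyl}-4-hydroxy-1-{[2-(trimethylsilyl)ethoxy]methoxy}pyridin-2(1H)-one
Conditions: LiI, EtOAc, 60 °C, dark; cold dilute HCl work-up
Reagents that add atoms: none
Why: Lithium chelated between the C3 acyl oxygen and the C4 methoxy oxygen activates this doubly vinylogous methyl ester toward SN2 attack of iodide at the methyl carbon (nucleophilic O-demethylation of a chelated β-methoxy enone), which should free the acidic 4-hydroxyl without base and leave the triene, the silyl ethers and the tertiary alcohol untouched.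

Step 16
Reactants: 27 the 4-hydroxy pyridone
Product: 28 5-(cis-1,4-dihydroxycyclohexyl)-1,4-dihydroxy-3-[(2E,4E,6E,8R)-8-(hydroxymethyl)deca-2,4,6-trienoyl]pyridin-2(1H)-one (target)
Conditions: Bu4NF, THF, 0 °C → rt; dilute HCl to pH 3
Reagents that add atoms: none
Why: Fluoride cleaves both TBS ethers and fragments the SEM group (loss of Me3SiF, ethene and formaldehyde, the N-oxidopyridone being a good leaving group) in a global desilylation, and because the 4-hydroxy-3-acylpyridone is present as its anion the trienone is deactivated toward vinylogous deprotonation, so C8' and the all-E triene should survive.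

**Compound list**

1 | 5-bromo-2,4-dimethoxypyridine | COc1cc(OC)c(Br)cn1 | starting material
2 | 4-[(tert-butyldimethylsilyl)oxy]cyclohexan-1-one | CC(C)(C)[Si](C)(C)OC1CCC(=O)CC1 | starting material
3 | (4,6-dimethoxypyridin-3-yl)lithium | COc1cc(OC)c([Li])cn1 | intermediate
4 | cis-4-[(tert-butyldimethylsilyl)oxy]-1-(4,6-dimethoxypyridin-3-yl)cyclohexan-1-ol (OH and OTBS cis) | COc1cc(OC)c([C@]2(O)CC[C@@H](O[Si](C)(C)C(C)(C)C)CC2)cn1 | intermediate
5 | 5-{cis-4-[(tert-butyldimethylsilyl)oxy]-1-hydroxycyclohexyl}-2,4-dimethoxypyridine 1-oxide | COc1cc(OC)c([C@]2(O)CC[C@@H](O[Si](C)(C)C(C)(C)C)CC2)c[n+]1[O-] | intermediate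
6 | 1-acetoxy-5-{cis-4-[(tert-butyldimethylsilyl)oxy]-1-hydroxycyclohexyl}-4-methoxypyridin-2(1H)-one | O=c1cc(OC)c([C@]2(O)CC[C@@H](O[Si](C)(C)C(C)(C)C)CC2)cn1OC(C)=O | intermediate
7 | 5-{cis-4-[(tert-butyldimethylsilyl)oxy]-1-hydroxycyclohexyl}-1-hydroxy-4-methoxypyridin-2(1H)-one | O=c1cc(OC)c([C@]2(O)CC[C@@H](O[Si](C)(C)C(C)(C)C)CC2)cn1O | intermediate
8 | 5-{cis-4-[(tert-butyldimethylsilyl)oxy]-1-hydroxycyclohexyl}-4-methoxy-1-{[2-(trimethylsilyl)ethoxy]methoxy}pyridin-2(1H)-one | O=c1cc(OC)c([C@]2(O)CC[C@@H](O[Si](C)(C)C(C)(C)C)CC2)cn1OCOCC[Si](C)(C)C | intermediate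
9 | 5-{cis-4-[(tert-butyldimethylsilyl)oxy]-1-hydroxycyclohexyl}-3-iodo-4-methoxy-1-{[2-(trimethylsilyl)ethoxy]methoxy}pyridin-2(1H)-one | O=c1c(I)c(OC)c([C@]2(O)CC[C@@H](O[Si](C)(C)C(C)(C)C)CC2)cn1OCOCC[Si](C)(C)C | intermediate
10 | butanal | CCCC=O | starting material
11 | formaldehyde | C=O | starting material
12 | ethyl (triphenylphosphoranylidene)acetate | CCOC(=O)C=P(c1ccccc1)(c1ccccc1)c1ccccc1 | starting material
13 | (S)-2-(hydroxymethyl)butanal | CC[C@H](C=O)CO | intermediate
14 | ethyl (2E,4R)-4-(hydroxymethyl)hex-2-enoate | CC[C@H](/C=C/C(=O)OCC)CO | intermediate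
15 | ethyl (2E,4R)-4-{[(tert-butyldimethylsilyl)oxy]methyl}hex-2-enoate | CC[C@H](/C=C/C(=O)OCC)CO[Si](C)(C)C(C)(C)C | intermediate
16 | (2E,4R)-4-{[(tert-butyldimethylsilyl)oxy]methyl}hex-2-en-1-ol | CC[C@H](/C=C/CO)CO[Si](C)(C)C(C)(C)C | intermediate
17 | (2E,4R)-4-{[(tert-butyldimethylsilyl)oxy]methyl}hex-2-enal | CC[C@H](/C=C/C=O)CO[Si](C)(C)C(C)(C)C | intermediate
18 | 3-bromo-1-(trimethylsilyl)prop-1-yne | C[Si](C)(C)C#CCBr | starting material
19 | triethyl phosphite | CCOP(OCC)OCC | starting material
20 | diethyl [3-(trimethylsilyl)prop-2-yn-1-yl]phosphonate | CCOP(=O)(CC#C[Si](C)(C)C)OCC | intermediate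
21 | lithium salt of the phosphonate carbanion of 20 | CCOP(=O)([CH-]C#C[Si](C)(C)C)OCC.[Li+] | intermediate
22 | tert-butyl{[(2R,3E,5E)-2-ethyl-8-(trimethylsilyl)octa-3,5-dien-7-yn-1-yl]oxy}dimethylsilane | CC[C@H](/C=C/C=C/C#C[Si](C)(C)C)CO[Si](C)(C)C(C)(C)C | intermediate
23 | tert-butyl{[(2R,3E,5E)-2-ethylocta-3,5-dien-7-yn-1-yl]oxy}dimethylsilane | CC[C@H](/C=C/C=C/C#C)CO[Si](C)(C)C(C)(C)C | intermediate
24 | tributyl[(1E,3E,5E,7R)-7-{[(tert-butyldimethylsilyl)oxy]methyl}nona-1,3,5-trien-1-yl]stannane | CC[C@H](/C=C/C=C/C=C/[Sn](CCCC)(CCCC)CCCC)CO[Si](C)(C)C(C)(C)C | intermediate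
25 | carbon monoxide | [C-]#[O+] | starting material
26 | 3-[(2E,4E,6E,8R)-8-{[(tert-butyldimethylsilyl)oxy]methyl}deca-2,4,6-trienoyl]-5-{cis-4-[(tert-butyldimethylsilyl)oxy]-1-hydroxycyclohexyl}-4-methoxy-1-{[2-(trimethylsilyl)ethoxy]methoxy}pyridin-2(1H)-one | CC[C@H](/C=C/C=C/C=C/C(=O)c1c(OC)c([C@]2(O)CC[C@@H](O[Si](C)(C)C(C)(C)C)CC2)cn(OCOCC[Si](C)(C)C)c1=O)CO[Si](C)(C)C(C)(C)C | intermediate
27 | 3-[(2E,4E,6E,8R)-8-{[(tert-butyldimethylsilyl)oxy]methyl}deca-2,4,6-trienoyl]-5-{cis-4-[(tert-butyldimethylsilyl)oxy]-1-hydroxycyclohexyl}-4-hydroxy-1-{[2-(trimethylsilyl)ethoxy]methoxy}pyridin-2(1H)-one | CC[C@H](/C=C/C=C/C=C/C(=O)c1c(O)c([C@]2(O)CC[C@@H](O[Si](C)(C)C(C)(C)C)CC2)cn(OCOCC[Si](C)(C)C)c1=O)CO[Si](C)(C)C(C)(C)C | intermediate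
28 | 5-(cis-1,4-dihydroxycyclohexyl)-1,4-dihydroxy-3-[(2E,4E,6E,8R)-8-(hydroxymethyl)deca-2,4,6-trienoyl]pyridin-2(1H)-one | CC[C@H](/C=C/C=C/C=C/C(=O)c1c(O)c([C@]2(O)CC[C@@H](O)CC2)cn(O)c1=O)CO | target

**Summary**

Total step count: 16 (steps 1–5 pyridone fragment, steps 6–13 stannane fragment including the side step 10, steps 14–16 union and deprotection).
Longest linear sequence: 10 steps (6, 7, 8, 9, 11, 12, 13, 14, 15, 16 from butanal).

**Steps most likely to fail**

Step 14. Direct, non-carbonylative coupling, or protodestannylation and homocoupling of the sensitive trienylstannane, may outrun acyl transfer. The fallback forms the ketone by addition and oxidation; it sets out from enal 17 and iodide 9 and comes back at 26. Enal 17 would be extended with triethyl 4-phosphonocrotonate (LiN(SiMe3)2, THF) to ethyl (2E,4E,6E,8R)-8-{[(tert-butyldimethylsilyl)oxy]methyl}deca-2,4,6-trienoate F1. Reduction with iBu2AlH would give (2E,4E,6E,8R)-8-{[(tert-butyldimethylsilyl)oxy]methyl}deca-2,4,6-trien-1-ol F2, and MnO2 would oxidize it to the corresponding trienal F3. Iodide 9 would be deprotonated at the tertiary OH with MeMgCl and exchanged with iPrMgCl·LiCl (THF, −40 °C) to the C3-magnesiated pyridone chloromagnesium alkoxide F4. Addition of F4 to F3 would give the secondary trienyl carbinol F5 as an epimer mixture of no consequence, and MnO2 oxidation of F5 would give 26.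

Step 3. Adventitious HCl may ionize the tertiary carbinol (dehydration to the cyclohexene), or chloride may demethylate O4 instead of O2. The fallback replaces the acyl chloride rearrangement by neutral hydrogenolysis; it sets out from ketone 2 and comes back at 7. Purchased 5-bromo-2-chloro-4-methoxypyridine would be treated with benzyl alcohol and NaH (SNAr) to give 2-(benzyloxy)-5-bromo-4-methoxypyridine F6. Bromine–lithium exchange (n-BuLi, THF, −78 °C) and addition to 2 would give cis-1-[6-(benzyloxy)-4-methoxypyridin-3-yl]-4-[(tert-butyldimethylsilyl)oxy]cyclohexan-1-ol F7. mCPBA would convert it to the N-oxide F8, and hydrogenolysis (H2, palladium on carbon, EtOH) would remove the benzyl group to give 7.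

Step 1. Facial selectivity of the carbonyl addition may be poor, and the ketone may be enolized by the aryllithium. The fallback sets the second carbinol centre by hydride reduction; it sets out from bromide 1 (through aryllithium 3) and comes back at 4. Aryllithium 3 would be added to 1,4-dioxaspiro[4.5]decan-8-one to give 8-(4,6-dimethoxypyridin-3-yl)-1,4-dioxaspiro[4.5]decan-8-ol F9. Mild ketal hydrolysis (pyridinium p-toluenesulfonate, aqueous acetone) would give 4-(4,6-dimethoxypyridin-3-yl)-4-hydroxycyclohexan-1-one F10. NaBH4 (MeOH, −20 °C) should attack axially on the chair with the aryl group equatorial, giving cis-1-(4,6-dimethoxypyridin-3-yl)cyclohexane-1,4-diol F11, and selective silylation of the secondary hydroxyl (TBSCl, imidazole) would give 4.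

Further compounds
F1 | step 14 | ethyl (2E,4E,6E,8R)-8-{[(tert-butyldimethylsilyl)oxy]methyl}deca-2,4,6-trienoate | CC[C@H](/C=C/C=C/C=C/C(=O)OCC)CO[Si](C)(C)C(C)(C)C
F2 | step 14 | (2E,4E,6E,8R)-8-{[(tert-butyldimethylsilyl)oxy]methyl}deca-2,4,6-trien-1-ol | CC[C@H](/C=C/C=C/C=C/CO)CO[Si](C)(C)C(C)(C)C
F3 | step 14 | (2E,4E,6E,8R)-8-{[(tert-butyldimethylsilyl)oxy]methyl}deca-2,4,6-trienal | CC[C@H](/C=C/C=C/C=C/C=O)CO[Si](C)(C)C(C)(C)C
F4 | step 14 | C3-chloromagnesio derivative of 9 as its chloromagnesium tertiary alkoxide | O=c1c([Mg]Cl)c(OC)c([C@]2(O[Mg]Cl)CC[C@@H](O[Si](C)(C)C(C)(C)C)CC2)cn1OCOCC[Si](C)(C)C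
F5 | step 14 | 3-[(2E,4E,6E,8R)-8-{[(tert-butyldimethylsilyl)oxy]methyl}-1-hydroxydeca-2,4,6-trien-1-yl]-5-{cis-4-[(tert-butyldimethylsilyl)oxy]-1-hydroxycyclohexyl}-4-methoxy-1-{[2-(trimethylsilyl)ethoxy]methoxy}pyridin-2(1H)-one (carbinol epimers) | CC[C@H](/C=C/C=C/C=C/C(O)c1c(OC)c([C@]2(O)CC[C@@H](O[Si](C)(C)C(C)(C)C)CC2)cn(OCOCC[Si](C)(C)C)c1=O)CO[Si](C)(C)C(C)(C)C
F6 | step 3 | 2-(benzyloxy)-5-bromo-4-methoxypyridine | COc1cc(OCc2ccccc2)ncc1Br
F7 | step 3 | cis-1-[6-(benzyloxy)-4-methoxypyridin-3-yl]-4-[(tert-butyldimethylsilyl)oxy]cyclohexan-1-ol | c1ccccc1COc1cc(OC)c([C@]2(O)CC[C@@H](O[Si](C)(C)C(C)(C)C)CC2)cn1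
F8 | step 3 | 2-(benzyloxy)-5-{cis-4-[(tert-butyldimethylsilyl)oxy]-1-hydroxycyclohexyl}-4-methoxypyridine 1-oxide | c1ccccc1COc1cc(OC)c([C@]2(O)CC[C@@H](O[Si](C)(C)C(C)(C)C)CC2)c[n+]1[O-]
F9 | step 1 | 8-(4,6-dimethoxypyridin-3-yl)-1,4-dioxaspiro[4.5]decan-8-ol | COc1cc(OC)c(C2(O)CCC3(CC2)OCCO3)cn1
F10 | step 1 | 4-(4,6-dimethoxypyridin-3-yl)-4-hydroxycyclohexan-1-one | COc1cc(OC)c(C2(O)CCC(=O)CC2)cn1
F11 | step 1 | cis-1-(4,6-dimethoxypyridin-3-yl)cyclohexane-1,4-diol | COc1cc(OC)c([C@]2(O)CC[C@@H](O)CC2)cn1
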